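## Retrosynthetic overview

1. Target 23 ⇐ Schenck ene reaction of singlet oxygen with the tetrasubstituted C4=C5 alkene of angelate 22, which installs the C5α–OOH group and the C4=C15 methylene together; 22 ⇐ bis-silyl ether 15 by deprotection, oxidation of C12 to the methyl ester and angeloylation.
2. 15 ⇐ monocyclic allenal 14 by the key C3–C4 ring closure, a Ni(0)-catalysed reductive allene–aldehyde cyclisation that forms ring A, the C3 carbinol centre and the C4=C5 alkene with C15 as a methyl group.
3. Enabling feature: the C3(O)–C4(=C15H2)–C5(OOH) array on ring A. The allylic hydroperoxide C4(=C15)–C5–OOH is the retron of an ene reaction on a C15H3–C4=C5 alkene, and the resulting C3(O)–C4(C15)=C5 unit maps onto a C3 aldehyde tethered from C10 plus an exocyclic allene C5=C4=C15 on ring B.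
4. 14 ⇐ C5 ketone 8 (ethynylation, then SN2′ hydride delivery; C5 epimers converge) ⇐ (+)-dihydrocarvone 1, with the C10 quaternary centre set by auxiliary-controlled Michael addition to acrylonitrile and the isopropenyl group oxidised to the precursor of the C11–C13 acrylate.
5. Ring order: ring B is the carvone-derived cyclohexane (present from the start); ring A is closed in step 7.

Key step: step 7

Remark: commercial (+)-dihydrocarvone is a mixture of C2 epimers with the same 5R configuration; this is immaterial because C2 becomes sp2 in step 1. Eudesmane numbering is used for ring positions; the target is read as methyl 3β-angeloyloxy-5α-hydroperoxyeudesma-4(15),11(13)-dien-12-oate, (3S,5S,7R,10S).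

## Route

Step 1
Reactants: 1 (+)-dihydrocarvone; 2 (R)-(+)-1-phenylethylamine; 3 acrylonitrile
Product: 6 3-[(1S,4R)-1-methyl-2-oxo-4-(prop-1-en-2-yl)cyclohexyl]propanenitrile, via ketimine 4 (not isolated), via cyanoethylated ketimine 5 (not isolated)
Conditions: 2, cat. TsOH, toluene, reflux (Dean–Stark); then 3, THF, 50 °C; then 20% aq. AcOH, rt
Reagents that add atoms: acrylonitrile (3), C=CC#N; water, O
Why: The ketimine reacts through its more substituted secondary-enamine tautomer in an auxiliary-controlled aza-ene-type Michael addition; the (R)-phenylethyl group should shield one enamine face so that C10 forms as 10S (methyl cis to the C7 substituent), both C2 epimers of 1 converge through the planar enamine, and mild acid hydrolysis releases the ketone.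

Step 2
Reactants: 6 3-[(1S,4R)-1-methyl-2-oxo-4-(prop-1-en-2-yl)cyclohexyl]propanenitrile
Product: 7 3-[(1S,4R)-4-(3-hydroxyprop-1-en-2-yl)-1-methyl-2-oxocyclohexyl]propanenitrile
Conditions: SeO2 (0.5 equiv), t-BuOOH (3 equiv), CH2Cl2, rt
Reagents that add atoms: selenium dioxide (catalytic oxygen carrier), O=[Se]=O; tert-butyl hydroperoxide (terminal oxidant), CC(C)(C)OO
Why: Riley-type allylic oxidation (ene reaction, then [2,3]-sigmatropic shift) at the only alkene should oxidise the allylic CH3 in preference to the C7 methine and leave the ketone α-CH2 untouched at room temperature; no stereocentre is affected.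

Step 3
Reactants: 7 3-[(1S,4R)-4-(3-hydroxyprop-1-en-2-yl)-1-methyl-2-oxocyclohexyl]propanenitrile
Product: 8 3-[(1S,4R)-4-[3-(tert-butyldimethylsilyloxy)prop-1-en-2-yl]-1-methyl-2-oxocyclohexyl]propanenitrile
Conditions: TBSCl, imidazole, DMF, rt
Reagents that add atoms: tert-butyldimethylsilyl chloride, CC(C)(C)[Si](C)(C)Cl
Why: Standard silylation of the primary allylic alcohol masks C12–OH against the organometallic, hydride and low-valent metal steps that follow.

Step 4
Reactants: 8 3-[(1S,4R)-4-[3-(tert-butyldimethylsilyloxy)prop-1-en-2-yl]-1-methyl-2-oxocyclohexyl]propanenitrile; 9 ethynylmagnesium bromide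
Product: 11 (2S,5R)-5-[3-(tert-butyldimethylsilyloxy)prop-1-en-2-yl]-2-(2-cyanoethyl)-1-ethynyl-2-methylcyclohexyl methyl carbonate (mixture of C1 epimers), via bromomagnesium alkoxide 10 (not isolated)
Conditions: HC≡CMgBr (3 equiv), THF, 0 °C to rt; then ClCO2Me, 0 °C to rt
Reagents that add atoms: ethynylmagnesium bromide (9), C#C[Mg]Br; methyl chloroformate, COC(=O)Cl
Why: Acetylide 1,2-addition to the hindered α-quaternary ketone (as in 17-ketosteroid ethynylation) should outpace attack on the nitrile, and the tertiary alkoxide is trapped in situ as the carbonate; the new C5 centre forms as a mixture that need not be separated because C5 becomes sp2 in step 5.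

Step 5
Reactants: 11 propargylic methyl carbonate (C5 epimers)
Product: 12 3-[(1S,4R)-4-[3-(tert-butyldimethylsilyloxy)prop-1-en-2-yl]-2-ethenylidene-1-methylcyclohexyl]propanenitrile
Conditions: Pd2(dba)3·CHCl3 (2.5 mol %), n-Bu3P (10 mol %), HCO2NH4 (2 equiv), THF, 25–40 °C
Reagents that add atoms: none
Why: Pd-catalysed formate hydrogenolysis of a propargylic carbonate: SN2′ oxidative addition gives an allenylpalladium species, formate exchange and decarboxylation deliver hydride, and reductive elimination gives the terminal allene, so both C5 epimers converge on one compound.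

Step 6
Reactants: 12 3-[(1S,4R)-4-[3-(tert-butyldimethylsilyloxy)prop-1-en-2-yl]-2-ethenylidene-1-methylcyclohexyl]propanenitrile
Product: 14 3-[(1S,4R)-4-[3-(tert-butyldimethylsilyloxy)prop-1-en-2-yl]-2-ethenylidene-1-methylcyclohexyl]propanal, via N-aluminio aldimine 13 (not isolated)
Conditions: DIBAL-H (1.2 equiv), toluene, −78 °C; then aq. Rochelle salt, rt
Reagents that add atoms: water, O
Why: DIBAL-H adds once to the nitrile at −78 °C and the N-aluminio aldimine is hydrolysed to the aldehyde on work-up; the allene, the alkene and the silyl ether are inert under these conditions.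

Step 7
Reactants: 14 3-[(1S,4R)-4-[3-(tert-butyldimethylsilyloxy)prop-1-en-2-yl]-2-ethenylidene-1-methylcyclohexyl]propanal
Product: 15 (3S,7R,10S)-12-(tert-butyldimethylsilyloxy)-3β-(triethylsilyloxy)eudesma-4,11(13)-diene
Conditions: Ni(cod)2 (10 mol %), IPr [1,3-bis(2,6-diisopropylphenyl)imidazol-2-ylidene] (10 mol %), Et3SiH (2 equiv), THF, rt, 14 added slowly at high dilution
Reagents that add atoms: triethylsilane, CC[SiH](CC)CC
Why: Proposed new method: Ni(0)–NHC should couple the C3 aldehyde with the terminal C4=C15 π bond of the allene by oxidative cyclisation (C3–C4 bond, O–Ni–C15 nickelacycle, i.e. an η3-allyl nickel alkoxide over C15–C4–C5), σ-bond metathesis with Et3SiH then gives the silyl ether and an allyl nickel hydride, and C–H reductive elimination at the unhindered C15 terminus releases the tetrasubstituted C4=C5 alkene with C15 as a methyl group. The closest known reaction type is the Ni(0)/NHC-catalysed three-component reductive coupling of allenes, aldehydes and silanes, which joins the aldehyde carbon to the central allene carbon, together with Ni-catalysed reductive cyclisations of ynals; the intramolecular version on an exocyclic 1,1-disubstituted allene is the new element. Ring A (C1–C2–C3–C4–C5–C10) closes as a six-membered ring by attack on the sp carbon C4, exo with respect to the reacting C4=C15 π bond. The only new stereocentre, C3, should be set by the metallacycle: the O–Ni–C15 chelate holds the C3–O bond near the plane of the nascent C4=C5 alkene (pseudo-equatorial), and in the half-chair imposed by the C10 quaternary centre (axial angular methyl, ring B chair with the C7 substituent equatorial) that position is 3β (3S). The step needs attack at C4 rather than C5 and hydride delivery to C15 rather than C5; the substrate secures both, because the C4=C15 π lobes lie in the plane of the C6–C5–C10 bonds and point at the tethered aldehyde while C5 is fully substituted and neopentylic, and slow addition at high dilution should suppress allene hydrosilylation and oligomerisation.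

Step 8
Reactants: 15 (3S,7R,10S)-12-(tert-butyldimethylsilyloxy)-3β-(triethylsilyloxy)eudesma-4,11(13)-diene
Product: 16 (3S,7R,10S)-eudesma-4,11(13)-diene-3β,12-diol
Conditions: TBAF (3 equiv), THF, 0 °C to rt
Reagents that add atoms: none
Why: Fluoride-mediated desilylation should cleave both silyl ethers under non-acidic conditions that do not ionise the tertiary-allylic C3–O system.

Step 9
Reactants: 16 (3S,7R,10S)-eudesma-4,11(13)-diene-3β,12-diol
Product: 17 3β-hydroxyeudesma-4,11(13)-dien-12-al
Conditions: TEMPO (10 mol %), PhI(OAc)2 (1.1 equiv), CH2Cl2, 0 °C to rt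
Reagents that add atoms: none
Why: Oxoammonium oxidation (TEMPO/PhI(OAc)2) is strongly selective for the unhindered primary allylic alcohol over the secondary C3 carbinol flanked by the tetrasubstituted alkene, and stops at the aldehyde.

Step 10
Reactants: 17 3β-hydroxyeudesma-4,11(13)-dien-12-al
Product: 18 3β-hydroxyeudesma-4,11(13)-dien-12-oic acid
Conditions: NaClO2, NaH2PO4, 2-methyl-2-butene (large excess), t-BuOH/H2O, 0 °C to rt
Reagents that add atoms: sodium chlorite, [Na+].[O-]Cl=O
Why: Pinnick oxidation converts the 2-substituted acrolein to the acrylic acid without alkene migration, the excess 2-methyl-2-butene scavenging HOCl before it can attack the electron-rich C4=C5 bond.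

Step 11
Reactants: 18 3β-hydroxyeudesma-4,11(13)-dien-12-oic acid
Product: 19 methyl 3β-hydroxyeudesma-4,11(13)-dien-12-oate
Conditions: TMSCHN2, toluene/MeOH (4:1), 0 °C
Reagents that add atoms: trimethylsilyldiazomethane, C[Si](C)(C)C=[N+]=[N-]
Why: Diazoalkane O-methylation is specific for the carboxylic acid and leaves the secondary alcohol free.

Step 12
Reactants: 19 methyl 3β-hydroxyeudesma-4,11(13)-dien-12-oate; 20 angelic acid
Product: 22 methyl 3β-angeloyloxyeudesma-4,11(13)-dien-12-oate, via mixed anhydride 21 (not isolated)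
Conditions: 20, 2,4,6-Cl3C6H2COCl, Et3N, toluene, rt; then 19, toluene, 80 °C
Reagents that add atoms: angelic acid (20), C/C=C(/C)C(=O)O
Why: Yamaguchi esterification through the mixed anhydride acylates the C3 alcohol with retention at C3, and omitting a nucleophilic acyl-transfer catalyst should keep the (Z)-2-methylbut-2-enoyl geometry from isomerising to the tiglate.

Step 13
Reactants: 22 methyl 3β-angeloyloxyeudesma-4,11(13)-dien-12-oate
Product: 23 methyl (3S,5S,7R,10S)-3β-angeloyloxy-5α-hydroperoxyeudesma-4(15),11(13)-dien-12-oate (target)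
Conditions: O2, hν (visible), tetraphenylporphyrin (1 mol %), CH2Cl2, −20 °C
Reagents that add atoms: dioxygen, O=O
Why: Schenck ene reaction: singlet oxygen should add to the only electron-rich alkene (C4=C5) from the α face, anti to the axial C10 methyl, bonding to C5 and abstracting a C15 hydrogen so that the double bond moves to C4=C15 and C5 becomes 5α-OOH (5S); abstraction from C15 rather than C6 or C3 is favoured by the geminal-directing effect of the electron-withdrawing allylic acyloxy group and the deactivated C3–H bond, and the acrylate and angelate alkenes are too electron-poor to compete.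

## Compound list

1 | (+)-dihydrocarvone, (2R,5R)-2-methyl-5-(prop-1-en-2-yl)cyclohexan-1-one (commercial material also contains the 2S epimer) | C[C@@H]1CC[C@H](CC1=O)C(C)=C | starting material
2 | (R)-(+)-1-phenylethylamine | C[C@@H](N)c1ccccc1 | starting material
3 | acrylonitrile | C=CC#N | starting material
4 | ketimine of 1 with 2 (C2 epimers, in equilibrium with the secondary enamine) | CC1CC[C@H](CC1=N[C@H](C)c1ccccc1)C(C)=C | intermediate
5 | cyanoethylated ketimine | N#CCC[C@]1(C)CC[C@H](CC1=N[C@H](C)c1ccccc1)C(C)=C | intermediate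
6 | 3-[(1S,4R)-1-methyl-2-oxo-4-(prop-1-en-2-yl)cyclohexyl]propanenitrile | N#CCC[C@]1(C)CC[C@H](CC1=O)C(C)=C | intermediate
7 | 3-[(1S,4R)-4-(3-hydroxyprop-1-en-2-yl)-1-methyl-2-oxocyclohexyl]propanenitrile | N#CCC[C@]1(C)CC[C@H](CC1=O)C(=C)CO | intermediate
8 | 3-[(1S,4R)-4-[3-(tert-butyldimethylsilyloxy)prop-1-en-2-yl]-1-methyl-2-oxocyclohexyl]propanenitrile | N#CCC[C@]1(C)CC[C@H](CC1=O)C(=C)CO[Si](C)(C)C(C)(C)C | intermediate
9 | ethynylmagnesium bromide | C#C[Mg]Br | starting material
10 | bromomagnesium alkoxide of the tertiary ethynyl carbinol (C5 epimers) | N#CCC[C@]1(C)CC[C@H](CC1(C#C)O[Mg]Br)C(=C)CO[Si](C)(C)C(C)(C)C | intermediate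
11 | (2S,5R)-5-[3-(tert-butyldimethylsilyloxy)prop-1-en-2-yl]-2-(2-cyanoethyl)-1-ethynyl-2-methylcyclohexyl methyl carbonate (C1 epimers) | N#CCC[C@]1(C)CC[C@H](CC1(C#C)OC(=O)OC)C(=C)CO[Si](C)(C)C(C)(C)C | intermediate
12 | 3-[(1S,4R)-4-[3-(tert-butyldimethylsilyloxy)prop-1-en-2-yl]-2-ethenylidene-1-methylcyclohexyl]propanenitrile | N#CCC[C@]1(C)CC[C@H](CC1=C=C)C(=C)CO[Si](C)(C)C(C)(C)C | intermediate
13 | N-(diisobutylaluminio) aldimine of 14 | CC(C)C[Al](CC(C)C)N=CCC[C@]1(C)CC[C@H](CC1=C=C)C(=C)CO[Si](C)(C)C(C)(C)C | intermediate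
14 | 3-[(1S,4R)-4-[3-(tert-butyldimethylsilyloxy)prop-1-en-2-yl]-2-ethenylidene-1-methylcyclohexyl]propanal | O=CCC[C@]1(C)CC[C@H](CC1=C=C)C(=C)CO[Si](C)(C)C(C)(C)C | intermediate
15 | (3S,7R,10S)-12-(tert-butyldimethylsilyloxy)-3β-(triethylsilyloxy)eudesma-4,11(13)-diene | C=C(CO[Si](C)(C)C(C)(C)C)[C@@H]1CC[C@@]2(C)CC[C@H](O[Si](CC)(CC)CC)C(C)=C2C1 | intermediate
16 | (3S,7R,10S)-eudesma-4,11(13)-diene-3β,12-diol | C=C(CO)[C@@H]1CC[C@@]2(C)CC[C@H](O)C(C)=C2C1 | intermediate
17 | 3β-hydroxyeudesma-4,11(13)-dien-12-al | C=C(C=O)[C@@H]1CC[C@@]2(C)CC[C@H](O)C(C)=C2C1 | intermediate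
18 | 3β-hydroxyeudesma-4,11(13)-dien-12-oic acid | C=C(C(=O)O)[C@@H]1CC[C@@]2(C)CC[C@H](O)C(C)=C2C1 | intermediate
19 | methyl 3β-hydroxyeudesma-4,11(13)-dien-12-oate | C=C(C(=O)OC)[C@@H]1CC[C@@]2(C)CC[C@H](O)C(C)=C2C1 | intermediate
20 | angelic acid, (Z)-2-methylbut-2-enoic acid | C/C=C(/C)C(=O)O | starting material
21 | angelic 2,4,6-trichlorobenzoic mixed anhydride | C/C=C(/C)C(=O)OC(=O)c1c(Cl)cc(Cl)cc1Cl | intermediate
22 | methyl 3β-angeloyloxyeudesma-4,11(13)-dien-12-oate | C=C(C(=O)OC)[C@@H]1CC[C@@]2(C)CC[C@H](OC(=O)/C(C)=C\C)C(C)=C2C1 | intermediate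
23 | methyl (3S,5S,7R,10S)-3β-angeloyloxy-5α-hydroperoxyeudesma-4(15),11(13)-dien-12-oate | C=C(C(=O)OC)[C@@H]1CC[C@@]2(C)CC[C@H](OC(=O)/C(C)=C\C)C(=C)[C@]2(OO)C1 | target

## Step count and risks

Total step count: 13. Longest linear sequence: 13 steps (1 to 23).

Steps most likely to fail:

1. Step 7 (Proposed new method). The catalyst may spend the silane on allene hydrosilylation or aldehyde reduction, hydride may be delivered to C5 instead of C15 (giving the 4(15)-ene), or facial control at C3 may be poor. The fallback uses known chemistry, keeps the C3–C4 ring closure, sets out from 6 and returns at 16. Wittig ethylidenation of 6 (EtPPh3Br, KOt-Bu, toluene, reflux) should give 3-[(1S,4R)-2-ethylidene-1-methyl-4-(prop-1-en-2-yl)cyclohexyl]propanenitrile F1 as an E/Z mixture. Nitrile hydrolysis (KOH, ethylene glycol, 150 °C) gives 3-[(1S,4R)-2-ethylidene-1-methyl-4-(prop-1-en-2-yl)cyclohexyl]propanoic acid F2, and oxalyl chloride gives the acid chloride F3. SnCl4 (CH2Cl2, −78 °C) then effects intramolecular Friedel–Crafts-type acylation of the exocyclic alkene at C4; both alkene isomers converge through the C5 cation, which loses the C4 proton, to give (+)-α-cyperone F4. Riley oxidation (SeO2, t-BuOOH), selective for the isopropenyl group because the enone alkene is deactivated, gives 12-hydroxy-α-cyperone F5. Luche reduction (NaBH4, CeCl3·7H2O, MeOH, −78 °C; axial hydride delivery to the equatorial 3β-alcohol) returns diol 16.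

2. Step 13. Hydrogen abstraction may occur at C6 (leading to a 4-hydroperoxy-5-ene) or oxygen may approach from the β face. The fallback sets out from 19 and returns at 23, changing the directing group and the order of events. Photooxygenation of the free allylic alcohol 19 in a non-polar solvent, where hydrogen bonding of the C3–OH to the incoming oxygen is expected to reinforce abstraction from the geminal C15 methyl, should give methyl 3β-hydroxy-5α-hydroperoxyeudesma-4(15),11(13)-dien-12-oate F6. The hydroperoxide is masked with 2-methoxypropene/PPTS as the 2-methoxyprop-2-yl peroxyketal F7. Yamaguchi angeloylation as in step 12, at the lowest workable temperature, gives the angeloylated peroxyketal F8, and AcOH/THF/H2O releases 23.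

3. Step 12. The angeloyl unit may isomerise to the tigloyl unit, and acylation of the hindered allylic alcohol may be slow. The fallback sets out from 19 and returns at 22, building the Z-alkene on the molecule instead of transferring it. Esterification of 19 with 2-[bis(2,2,2-trifluoroethoxy)phosphoryl]propanoic acid (DCC, DMAP, CH2Cl2) gives methyl 3β-{2-[bis(2,2,2-trifluoroethoxy)phosphoryl]propanoyloxy}eudesma-4,11(13)-dien-12-oate F9. Still–Gennari olefination with acetaldehyde (KHMDS, 18-crown-6, THF, −78 °C) should then give the (Z)-2-methylbut-2-enoate 22 directly.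

Further compounds
F1 | step 7 | 3-[(1S,4R)-2-ethylidene-1-methyl-4-(prop-1-en-2-yl)cyclohexyl]propanenitrile (E/Z mixture) | N#CCC[C@]1(C)CC[C@H](CC1=CC)C(C)=C
F2 | step 7 | 3-[(1S,4R)-2-ethylidene-1-methyl-4-(prop-1-en-2-yl)cyclohexyl]propanoic acid (E/Z mixture) | OC(=O)CC[C@]1(C)CC[C@H](CC1=CC)C(C)=C
F3 | step 7 | 3-[(1S,4R)-2-ethylidene-1-methyl-4-(prop-1-en-2-yl)cyclohexyl]propanoyl chloride (E/Z mixture) | ClC(=O)CC[C@]1(C)CC[C@H](CC1=CC)C(C)=C
F4 | step 7 | (+)-α-cyperone, (4aS,7R)-1,4a-dimethyl-7-(prop-1-en-2-yl)-4,4a,5,6,7,8-hexahydronaphthalen-2(3H)-one | CC(=C)[C@@H]1CC[C@@]2(C)CCC(=O)C(C)=C2C1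
F5 | step 7 | 12-hydroxy-α-cyperone, 12-hydroxyeudesma-4,11(13)-dien-3-one | C=C(CO)[C@@H]1CC[C@@]2(C)CCC(=O)C(C)=C2C1
F6 | step 13 | methyl 3β-hydroxy-5α-hydroperoxyeudesma-4(15),11(13)-dien-12-oate | C=C(C(=O)OC)[C@@H]1CC[C@@]2(C)CC[C@H](O)C(=C)[C@]2(OO)C1
F7 | step 13 | methyl 3β-hydroxy-5α-(2-methoxyprop-2-ylperoxy)eudesma-4(15),11(13)-dien-12-oate | C=C(C(=O)OC)[C@@H]1CC[C@@]2(C)CC[C@H](O)C(=C)[C@]2(OOC(C)(C)OC)C1
F8 | step 13 | methyl 3β-angeloyloxy-5α-(2-methoxyprop-2-ylperoxy)eudesma-4(15),11(13)-dien-12-oate | C=C(C(=O)OC)[C@@H]1CC[C@@]2(C)CC[C@H](OC(=O)/C(C)=C\C)C(=C)[C@]2(OOC(C)(C)OC)C1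
F9 | step 12 | methyl 3β-{2-[bis(2,2,2-trifluoroethoxy)phosphoryl]propanoyloxy}eudesma-4,11(13)-dien-12-oate | C=C(C(=O)OC)[C@@H]1CC[C@@]2(C)CC[C@H](OC(=O)C(C)P(=O)(OCC(F)(F)F)OCC(F)(F)F)C(C)=C2C1
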